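**Retrosynthetic overview**
1. Target 14 is cut at C2–C1': a C2-zincated 3-methoxychromone (an α-metallated enol ether, i.e. a masked acyl anion / β-acylvinyl anion made from 9) adds to C5 of 2-methoxy-1,4-benzoquinone 10. Ring B therefore arrives last, already as the free 2',5'-hydroquinone.
2. Chromone 9 comes from ring A by closing ring C: the C4–C4a bond by Friedel–Crafts acylation with methoxyacetic acid 7, and C2 from DMF.
3. The ring A nucleophile 6 (2,4-dimethoxyphloroglucinol) comes from syringol 1 by dibromination (phenol masked as acetate) and double hydroxylation.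
4. Ring order: A (bought, oxygenation adjusted), then C, then B.

Assumption: the target has no stereocentre and no configurationally stable axis, so it is achiral and there is no enantiomer to control.

**Step 1**
Reactants: 1 2,6-dimethoxyphenol (syringol)
Product: 3 3,5-dibromo-2,6-dimethoxyphenyl acetate, via 2,6-dimethoxyphenyl acetate 2 (not isolated)
Conditions: Ac2O (1.5 equiv), NaOAc (4 equiv), AcOH, 100 °C; then Br2 (2.1 equiv), 20 to 40 °C
Reagents that add atoms: acetic anhydride CC(=O)OC(C)=O; bromine BrBr
Why: O-acetylation turns off the para-directing phenol, so electrophilic aromatic bromination is steered by the two methoxy groups to C3 and then C5 (each ortho to one OMe and para to the other), while NaOAc buffers the HBr so that neither the ester nor the methyl ethers are cleaved.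

**Step 2**
Reactants: 3 3,5-dibromo-2,6-dimethoxyphenyl acetate
Product: 6 2,4-dimethoxybenzene-1,3,5-triol, via dibromophenol 4 (not isolated), via bromoresorcinol 5 (not isolated)
Conditions: Cu(acac)2 (10 mol %), N,N'-bis(4-hydroxy-2,6-dimethylphenyl)oxalamide (10 mol %), LiOH·H2O (8 equiv), degassed DMSO/H2O 4:1, 80 °C, Ar; then aq HCl to pH 3 under Ar
Reagents that add atoms: lithium hydroxide monohydrate O.[Li+].[OH-]
Why: Hydroxide first saponifies the acetate, and copper/oxalamide-catalysed Ullmann-type hydroxylation then replaces both aryl bromides (each has only one ortho substituent) by OH to give the symmetrical triol, which is acidified before any contact with air because the triphenoxide is oxidation-prone.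

**Step 3**
Reactants: 6 2,4-dimethoxybenzene-1,3,5-triol; 7 methoxyacetic acid
Product: 9 5,7-dihydroxy-3,6,8-trimethoxy-4H-chromen-4-one, via methoxyacetyl ketone 8 (not isolated)
Conditions: 7 (1.1 equiv), BF3·OEt2 (solvent and Lewis acid), 85 °C, Ar; then DMF, MsCl (3 equiv), 70 °C; aq NaOAc work-up
Reagents that add atoms: N,N-dimethylformamide CN(C)C=O
Why: Friedel–Crafts acylation can only occur at the single free ring carbon (flanked by two OH groups), and the resulting ortho-hydroxy ketone, as its boron chelate, undergoes Vilsmeier-type aminomethylenation at the CH2(OMe) carbon followed by ring closure with loss of dimethylamine, as in the one-pot deoxybenzoin-to-isoflavone protocol; the two ortho OH groups are equivalent by symmetry, so only one chromone can form.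

**Step 4**
Reactants: 9 5,7-dihydroxy-3,6,8-trimethoxy-4H-chromen-4-one; 10 2-methoxy-1,4-benzoquinone
Product: 14 5,7,2',5'-tetrahydroxy-3,6,8,4'-tetramethoxyflavone, via bis-TMS ether 11 (not isolated), via chromon-2-ylzinc chloride 12 (not isolated), via tris-TMS adduct 13 (not isolated)
Conditions: HMDS, TMSCl (cat.), 110 °C, then evaporate; TMPZnCl·LiCl (1.3 equiv), THF, 25 °C; cannulate into 10 (1.5 equiv), [RhCl(cod)]2 (2.5 mol %), TMSCl (1.5 equiv), THF, 0 to 25 °C; then 1 M HCl in MeOH, 25 °C
Reagents that add atoms: none
Why: Proposed new method: transient silylation removes the two acidic phenols and the hindered zinc amide then takes the only remaining acidic C–H (C2–H, alpha to the ring oxygen, ring A being fully substituted), giving an alpha-metallated enol ether in which the normally electrophilic C2 is nucleophilic; zinc-to-rhodium transmetallation and carborhodation of the unsubstituted C5=C6 bond of the quinone by the monovalent rhodium catalyst place the chromonyl group at C5 (beta to the more electrophilic C1 carbonyl, the C4 carbonyl being a deactivated vinylogous ester), TMSCl silylates the rhodium oxa-pi-allyl to turn the catalyst over, the dienone tautomerises to the hydroquinone and methanolic HCl strips the TMS ethers; the closest known reaction types are the rhodium-catalysed 1,4-addition of arylzinc chlorides to enones with TMSCl and the insertion of aryl–rhodium species into benzoquinone to give arylhydroquinones; no stereocentre is formed.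

**Compound list**
1 | 2,6-dimethoxyphenol (syringol) | COc1cccc(OC)c1O | starting material
2 | 2,6-dimethoxyphenyl acetate | CC(=O)Oc1c(OC)cccc1OC | intermediate
3 | 3,5-dibromo-2,6-dimethoxyphenyl acetate | CC(=O)Oc1c(OC)c(Br)cc(Br)c1OC | intermediate
4 | 3,5-dibromo-2,6-dimethoxyphenol (present as lithium phenoxide) | COc1c(Br)cc(Br)c(OC)c1O | intermediate
5 | 5-bromo-2,4-dimethoxybenzene-1,3-diol (present as lithium phenoxide) | COc1c(O)cc(Br)c(OC)c1O | intermediate
6 | 2,4-dimethoxybenzene-1,3,5-triol | COc1c(O)cc(O)c(OC)c1O | intermediate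
7 | methoxyacetic acid | COCC(=O)O | starting material
8 | 1-(2,4,6-trihydroxy-3,5-dimethoxyphenyl)-2-methoxyethan-1-one | COCC(=O)c1c(O)c(OC)c(O)c(OC)c1O | intermediate
9 | 5,7-dihydroxy-3,6,8-trimethoxy-4H-chromen-4-one | COc1coc2c(OC)c(O)c(OC)c(O)c2c1=O | intermediate
10 | 2-methoxy-1,4-benzoquinone (2-methoxycyclohexa-2,5-diene-1,4-dione) | COC1=CC(=O)C=CC1=O | starting material
11 | 3,6,8-trimethoxy-5,7-bis(trimethylsilyloxy)-4H-chromen-4-one | COc1coc2c(OC)c(O[Si](C)(C)C)c(OC)c(O[Si](C)(C)C)c2c1=O | intermediate
12 | [3,6,8-trimethoxy-4-oxo-5,7-bis(trimethylsilyloxy)-4H-chromen-2-yl]zinc chloride, LiCl complex | COc1c([Zn]Cl)oc2c(OC)c(O[Si](C)(C)C)c(OC)c(O[Si](C)(C)C)c2c1=O.[Li+].[Cl-] | intermediate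
13 | 2-[2-hydroxy-4-methoxy-5-(trimethylsilyloxy)phenyl]-3,6,8-trimethoxy-5,7-bis(trimethylsilyloxy)-4H-chromen-4-one | COc1cc(O)c(-c2oc3c(OC)c(O[Si](C)(C)C)c(OC)c(O[Si](C)(C)C)c3c(=O)c2OC)cc1O[Si](C)(C)C | intermediate
14 | 5,7,2',5'-tetrahydroxy-3,6,8,4'-tetramethoxyflavone, i.e. 2-(2,5-dihydroxy-4-methoxyphenyl)-5,7-dihydroxy-3,6,8-trimethoxy-4H-chromen-4-one (achiral) | COc1cc(O)c(-c2oc3c(OC)c(O)c(OC)c(O)c3c(=O)c2OC)cc1O | target

**Totals**
Total step count: 4. Longest linear sequence: 4 (1 → 3 → 6 → 9 → 14).

**Three steps most likely to fail, with fallbacks**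

Step 4 (zincation and rhodium-catalysed addition to the quinone). The main risks are electron transfer from the organozinc to the quinone, C5/C6 regiochemistry, and incomplete silylation of the chelated 5-OH. The fallback sets out from 10 and 12 and comes back at 14. Quinone 10 is reduced with Na2S2O4 to 2-methoxybenzene-1,4-diol F4. This is protected with MOMCl/iPr2NEt as 2-methoxy-1,4-bis(methoxymethoxy)benzene F5. Iodination with NIS in MeCN, para to the methoxy group, gives 1-iodo-4-methoxy-2,5-bis(methoxymethoxy)benzene F6. Zinc reagent 12 is then joined to F6 by Negishi cross-coupling (Pd(OAc)2/SPhos, THF, 50 °C) to give 2-[4-methoxy-2,5-bis(methoxymethoxy)phenyl]-3,6,8-trimethoxy-5,7-bis(trimethylsilyloxy)-4H-chromen-4-one F7. HCl in MeOH at 50 °C removes the MOM and TMS groups together and gives 14.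

Step 2 (double hydroxylation to an air-sensitive triol under basic conditions). The fallback sets out from 3 and comes back at 6. Dibromide 3 is coupled with benzyl alcohol under palladium catalysis ([Pd(allyl)Cl]2, RockPhos, Cs2CO3, toluene, 90 °C). The acetate is lost by transesterification, giving 3,5-bis(benzyloxy)-2,6-dimethoxyphenol F1, which is stable and can be purified. Hydrogenolysis (H2, Pd/C, EtOAc) then releases 6 under neutral conditions, and the filtered solution is taken straight into step 3.

Step 3 (one-pot acylation and ring closure with an alkoxyacetic acid in place of an arylacetic acid). The fallback sets out from 6 and comes back at 9. A Hoesch reaction of 6 with methoxyacetonitrile (ZnCl2, HCl gas, Et2O, 0 °C) precipitates 1-(2,4,6-trihydroxy-3,5-dimethoxyphenyl)-2-methoxyethan-1-iminium chloride F2. Hydrolysis in water at 100 °C gives ketone 8, which is isolated. Claisen formylation of 8 with ethyl formate and sodium gives, after acidification, the cyclic hemiacetal 2,5,7-trihydroxy-3,6,8-trimethoxychroman-4-one F3 (racemic mixture of diastereomers). Warming F3 in AcOH with a little HCl dehydrates it to 9.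

**Further compounds**
F1 | step 2 | 3,5-bis(benzyloxy)-2,6-dimethoxyphenol | COc1c(OCc2ccccc2)cc(OCc2ccccc2)c(OC)c1O
F2 | step 3 | 1-(2,4,6-trihydroxy-3,5-dimethoxyphenyl)-2-methoxyethan-1-iminium chloride | COCC(=[NH2+])c1c(O)c(OC)c(O)c(OC)c1O.[Cl-]
F3 | step 3 | 2,5,7-trihydroxy-3,6,8-trimethoxychroman-4-one (racemic mixture of diastereomers) | COC1C(O)Oc2c(OC)c(O)c(OC)c(O)c2C1=O
F4 | step 4 | 2-methoxybenzene-1,4-diol | COc1cc(O)ccc1O
F5 | step 4 | 2-methoxy-1,4-bis(methoxymethoxy)benzene | COc1cc(OCOC)ccc1OCOC
F6 | step 4 | 1-iodo-4-methoxy-2,5-bis(methoxymethoxy)benzene | COc1cc(OCOC)c(I)cc1OCOC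
F7 | step 4 | 2-[4-methoxy-2,5-bis(methoxymethoxy)phenyl]-3,6,8-trimethoxy-5,7-bis(trimethylsilyloxy)-4H-chromen-4-one | COc1cc(OCOC)c(-c2oc3c(OC)c(O[Si](C)(C)C)c(OC)c(O[Si](C)(C)C)c3c(=O)c2OC)cc1OCOC
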